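**Plan**

1. Numbering used throughout: C1 lactone carbonyl, C2 CH2, C3 the CH on the peroxide, C4 the methyl-bearing carbon on the lactone oxygen, C5 CH2, C6 the peroxide carbon carrying methyl and the 12-phenyldodecyl chain.
2. Enabling feature: the γ-lactone (O–C1–C2–C3–C4) ties the C1 carboxyl to C4 through a two-atom tether from C3. Its C4–O bond can therefore be made by carboxylate addition to a C4=C5 double bond held in a 3,6-dihydro-1,2-dioxine (O–O–C3–C4=C5–C6), the ring that singlet oxygen gives from a C3=C4–C5=C6 diene.
3. Cuts, in retrosynthetic order: C5–H (back to C5–I); C4–O(lactone) with C5–I; the C1 oxidation level; both peroxide C–O bonds (C3–O, C6–O); the C4–C5 σ-bond of the diene; then C6–C7 of one vinyl iodide and C3–H of the other.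
4. Forward: (Z)-vinyl iodide by propyne carbocupration and (E)-vinyl iodide by hydrozirconation of pent-3-yn-1-ol; Negishi coupling to the (3E,5Z)-diene; 1,2-dioxine ring by [4+2]; enantiomer separation; C1 acid; γ-lactone ring by iodolactonisation; deiodination.
5. Stereochemistry: the C3/C6 relative configuration is the imprint of the two alkene geometries through a suprafacial cycloaddition; C4 follows from C3 through the cis ring fusion. Absolute configuration comes from separating the enantiomers of the dioxine alcohol on a chiral phase, so no auxiliary has to be attached or cleaved next to the base-sensitive ring.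

Key step: step 11

Assumption: the enantiomers of dioxine alcohol 17 are taken to be separable on a polysaccharide chiral phase. The (3S,6S) fraction would be identified by anomalous-dispersion X-ray analysis of iodolactone 20, or by the sign of rotation of 21 made from each fraction compared with natural plakortolide L.

**Route**

Step 1
Reactants: 1 12-phenyldodecanoic acid
Product: 2 12-phenyldodecan-1-ol
Conditions: LiAlH4, THF, 0 °C → rt; aqueous work-up
Reagents that add atoms: none
Why: Hydride reduction of a carboxylic acid to the primary alcohol; the phenyl ring and the alkyl chain are inert and no stereocentre is involved.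

Step 2
Reactants: 2 12-phenyldodecan-1-ol
Product: 3 (12-bromododecyl)benzene
Conditions: CBr4, PPh3, CH2Cl2, 0 °C → rt
Reagents that add atoms: carbon tetrabromide, BrC(Br)(Br)Br
Why: Appel bromination, an SN2 displacement of the alkoxyphosphonium ion at a primary carbon, should give the bromide needed for Grignard formation.

Step 3
Reactants: 3 (12-bromododecyl)benzene; 4 propyne
Product: 8 (Z)-1-iodo-2-methyl-14-phenyltetradec-1-ene, via 12-phenyldodecylmagnesium bromide 5 (not isolated), via 12-phenyldodecylcopper 6 (not isolated), via (Z)-2-methyl-14-phenyltetradec-1-enylcopper 7 (not isolated)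
Conditions: Mg, Et2O, reflux; CuBr·SMe2, Et2O/Me2S, −45 °C; propyne, −25 °C; I2, THF, −50 °C → rt
Reagents that add atoms: iodine, II
Why: Normant carbocupration adds the alkylcopper syn across propyne with the alkyl group on the internal carbon and copper on the terminal one, so chain and copper are cis, and iodinolysis with retention should give the (Z)-iodide that fixes the C5=C6 geometry.

Step 4
Reactants: 9 pent-3-yn-1-ol
Product: 10 tert-butyldimethyl(pent-3-yn-1-yloxy)silane
Conditions: TBSCl, imidazole, CH2Cl2, 0 °C → rt
Reagents that add atoms: tert-butyldimethylsilyl chloride, CC(C)(C)[Si](C)(C)Cl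
Why: Standard silylation of a primary alcohol; the ether masks the hydroxyl through the organometallic steps and the photooxygenation.

Step 5
Reactants: 10 tert-butyldimethyl(pent-3-yn-1-yloxy)silane
Product: 12 (E)-tert-butyl[(4-iodopent-3-en-1-yl)oxy]dimethylsilane, via alkenylzirconocene chloride 11 (not isolated)
Conditions: Cp2Zr(H)Cl (excess), THF, 50 °C; then I2, THF, 0 °C
Reagents that add atoms: iodine, II
Why: Hydrozirconation with Schwartz's reagent is a syn addition, and with excess reagent and gentle heating the regioisomers equilibrate to put zirconium on the less hindered methyl-bearing carbon, so iodinolysis with retention should give the (E)-iodide in which the methyl group and the CH2CH2O arm are cis.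

Step 6
Reactants: 12 (E)-tert-butyl[(4-iodopent-3-en-1-yl)oxy]dimethylsilane; 8 (Z)-1-iodo-2-methyl-14-phenyltetradec-1-ene
Product: 15 tert-butyl{[(3E,5Z)-4,6-dimethyl-18-phenyloctadeca-3,5-dien-1-yl]oxy}dimethylsilane, via alkenyllithium 13 (not isolated), via alkenylzinc chloride 14 (not isolated)
Conditions: 12, t-BuLi (2 equiv), Et2O, −78 °C; ZnCl2, THF, −78 → 0 °C; then 8, Pd(PPh3)4 (cat.), THF, rt
Reagents that add atoms: none
Why: Negishi coupling, in which iodine–lithium exchange, transmetalation to zinc and Pd(0) coupling all proceed with retention at sp2 carbon, so the two defined alkene geometries should be carried unchanged into the (3E,5Z)-diene.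

Step 7
Reactants: 15 tert-butyl{[(3E,5Z)-4,6-dimethyl-18-phenyloctadeca-3,5-dien-1-yl]oxy}dimethylsilane
Product: 16 rac-tert-butyl{2-[(3S,6S)-4,6-dimethyl-6-(12-phenyldodecyl)-3,6-dihydro-1,2-dioxin-3-yl]ethoxy}dimethylsilane
Conditions: O2, tetraphenylporphyrin (cat.), visible light, CH2Cl2, −20 °C
Reagents that add atoms: dioxygen, O=O
Why: Singlet oxygen [4+2] cycloaddition to the s-cis diene is suprafacial, so the two outside groups (the C3 side chain and the C6 methyl) should end up cis on the new dioxine, as a racemate because the diene faces are equivalent; the apolar solvent and low temperature are chosen to favour cycloaddition over the competing ene reaction.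

Step 8
Reactants: 16 rac-dioxine silyl ether
Product: 17 rac-2-[(3S,6S)-4,6-dimethyl-6-(12-phenyldodecyl)-3,6-dihydro-1,2-dioxin-3-yl]ethan-1-ol
Conditions: HF (48% aq.), MeCN, 0 °C
Reagents that add atoms: none
Why: Acidic fluoride desilylation frees the primary alcohol without basic fluoride or amine, either of which could remove the allylic C3–H and open the peroxide (Kornblum–DeLaMare), while dialkyl peroxides and the trisubstituted alkene tolerate dilute HF.

Step 9
Reactants: 17 rac-dioxine alcohol
Product: 18 2-[(3S,6S)-4,6-dimethyl-6-(12-phenyldodecyl)-3,6-dihydro-1,2-dioxin-3-yl]ethan-1-ol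
Conditions: preparative HPLC on an immobilised amylose tris(3,5-dimethylphenylcarbamate) phase, hexane/i-PrOH, rt
Reagents that add atoms: none
Why: Chromatographic enantiomer separation, in which the hydroxyl group and the phenyl ring provide the hydrogen-bonding and π contacts that carbamate phases discriminate, makes or breaks no bond, so it should fix the absolute configuration of C3 and C6 without exposing the dioxine to any reagent.

Step 10
Reactants: 18 (3S,6S)-dioxine alcohol
Product: 19 2-[(3S,6S)-4,6-dimethyl-6-(12-phenyldodecyl)-3,6-dihydro-1,2-dioxin-3-yl]acetic acid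
Conditions: TEMPO (cat.), PhI(OAc)2, MeCN/H2O, 0 °C → rt
Reagents that add atoms: water, O
Why: Oxoammonium-mediated oxidation takes the primary alcohol through the aldehyde hydrate to the acid under weakly acidic, amine-free conditions that should leave the O–O bond, the trisubstituted alkene and the benzylic CH2 untouched and give the β-peroxy aldehyde no base for retro-oxa-Michael opening.

Step 11
Reactants: 19 (3S,6S)-dioxine acetic acid
Product: 20 5-iodoplakortolide L [(3S,4R,5S,6S); cis-fused γ-lactone/1,2-dioxane with iodine on C5 trans to the C4–O bond]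
Conditions: I2, NaHCO3 (solid), MeCN, 0 °C, dark; Na2S2O3 work-up
Reagents that add atoms: iodine, II
Why: Iodine adds reversibly to either face of C4=C5, but only the iodonium ion on the face opposite the C3 acetic acid arm can be opened intramolecularly, and the carboxylate does so at C4 with anti geometry, which is the kinetic iodolactonisation of a γ,δ-unsaturated acid well known for cyclohex-2-enylacetic acids. The γ-lactone closes in the 5-exo-trig mode; the 6-endo alternative at C5 would give a bridged δ-lactone and would put oxygen on the less substituted carbon. The new C4 stereocentre is dictated by C3, because the two-atom tether can reach C4 only on its own face and so gives the cis-fused bicycle, and the C5 stereocentre (iodine trans to the new C–O bond) follows from anti addition and is erased in step 12. The step needs C4-over-C5 regioselectivity, one-face delivery and survival of the peroxide: the first two are secured by the tether length and by the methyl group that makes C4 the cation-stabilising terminus, the third by solid bicarbonate at 0 °C in place of any amine, so that the allylic C3–H is not removed (Kornblum–DeLaMare).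

Step 12
Reactants: 20 5-iodoplakortolide L
Product: 21 plakortolide L
Conditions: Bu3SnH, AIBN (cat.), toluene, 80 °C
Reagents that add atoms: none
Why: Radical chain dehalogenation, in which the stannyl radical abstracts iodine far faster than it attacks the O–O bond and the secondary C5 radical is quenched by the tin hydride before it can displace on the ring peroxide (for which the in-ring geometry is poor), should turn C5 into CH2 and leave C3, C4 and C6 unchanged.

**Compound list**

1 | 12-phenyldodecanoic acid | OC(=O)CCCCCCCCCCCc1ccccc1 | starting material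
2 | 12-phenyldodecan-1-ol | OCCCCCCCCCCCCc1ccccc1 | intermediate
3 | (12-bromododecyl)benzene | BrCCCCCCCCCCCCc1ccccc1 | intermediate
4 | propyne | CC#C | starting material
5 | 12-phenyldodecylmagnesium bromide | Br[Mg]CCCCCCCCCCCCc1ccccc1 | intermediate (not isolated)
6 | 12-phenyldodecylcopper (MgBr2/Me2S complex) | [Cu]CCCCCCCCCCCCc1ccccc1 | intermediate (not isolated)
7 | (Z)-(2-methyl-14-phenyltetradec-1-en-1-yl)copper (Cu cis to the chain) | [Cu]/C=C(/C)CCCCCCCCCCCCc1ccccc1 | intermediate (not isolated)
8 | (Z)-1-iodo-2-methyl-14-phenyltetradec-1-ene | I/C=C(/C)CCCCCCCCCCCCc1ccccc1 | intermediate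
9 | pent-3-yn-1-ol | CC#CCCO | starting material
10 | tert-butyldimethyl(pent-3-yn-1-yloxy)silane | CC#CCCO[Si](C)(C)C(C)(C)C | intermediate
11 | (E)-chlorobis(cyclopentadienyl)[5-(tert-butyldimethylsilyloxy)pent-2-en-2-yl]zirconium (Zr cis to H) | C/C(=C\CCO[Si](C)(C)C(C)(C)C)[Zr](Cl)(C1C=CC=C1)C1C=CC=C1 | intermediate (not isolated)
12 | (E)-tert-butyl[(4-iodopent-3-en-1-yl)oxy]dimethylsilane | C/C(I)=C\CCO[Si](C)(C)C(C)(C)C | intermediate
13 | (Z)-[5-(tert-butyldimethylsilyloxy)pent-2-en-2-yl]lithium (Li cis to H) | C/C([Li])=C\CCO[Si](C)(C)C(C)(C)C | intermediate (not isolated)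
14 | (E)-[5-(tert-butyldimethylsilyloxy)pent-2-en-2-yl]zinc chloride (Zn cis to H) | C/C([Zn]Cl)=C\CCO[Si](C)(C)C(C)(C)C | intermediate (not isolated)
15 | tert-butyl{[(3E,5Z)-4,6-dimethyl-18-phenyloctadeca-3,5-dien-1-yl]oxy}dimethylsilane | CC(C)(C)[Si](C)(C)OCC/C=C(C)/C=C(/C)CCCCCCCCCCCCc1ccccc1 | intermediate
16 | rac-tert-butyl{2-[(3S,6S)-4,6-dimethyl-6-(12-phenyldodecyl)-3,6-dihydro-1,2-dioxin-3-yl]ethoxy}dimethylsilane (racemate, one enantiomer drawn; C3 side chain and C6 methyl cis) | C[C@]1(CCCCCCCCCCCCc2ccccc2)C=C(C)[C@H](CCO[Si](C)(C)C(C)(C)C)OO1 | intermediate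
17 | rac-2-[(3S,6S)-4,6-dimethyl-6-(12-phenyldodecyl)-3,6-dihydro-1,2-dioxin-3-yl]ethan-1-ol (racemate, one enantiomer drawn) | C[C@]1(CCCCCCCCCCCCc2ccccc2)C=C(C)[C@H](CCO)OO1 | intermediate
18 | 2-[(3S,6S)-4,6-dimethyl-6-(12-phenyldodecyl)-3,6-dihydro-1,2-dioxin-3-yl]ethan-1-ol (single enantiomer) | C[C@]1(CCCCCCCCCCCCc2ccccc2)C=C(C)[C@H](CCO)OO1 | intermediate
19 | 2-[(3S,6S)-4,6-dimethyl-6-(12-phenyldodecyl)-3,6-dihydro-1,2-dioxin-3-yl]acetic acid | C[C@]1(CCCCCCCCCCCCc2ccccc2)C=C(C)[C@H](CC(=O)O)OO1 | intermediate
20 | 5-iodoplakortolide L, (3S,4R,5S,6S) | C[C@]1(CCCCCCCCCCCCc3ccccc3)[C@@H](I)[C@]2(C)OC(=O)C[C@@H]2OO1 | intermediate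
21 | plakortolide L, (3S,4S,6S) | C[C@]1(CCCCCCCCCCCCc2ccccc2)C[C@]2(C)OC(=O)C[C@@H]2OO1 | target

**Totals**

Total step count: 12. Longest linear sequence: 10 steps (1, 2, 3, 6, 7, 8, 9, 10, 11, 12 from 12-phenyldodecanoic acid).

**Steps most likely to fail**

Step 7. The Z-alkyl group on C6 disfavours the s-cis conformer, so ene hydroperoxidation at the allylic C–H bonds and stepwise oxygen transfer may outrun the concerted cycloaddition. That would lower the yield and erode the cis C3/C6 relationship. The fallback moves the cycloaddition to the carboxylic acid oxidation level, so that nothing but a separation stands between the cycloaddition and the key step. It sets out from 15. TBAF in THF would give (3E,5Z)-4,6-dimethyl-18-phenyloctadeca-3,5-dien-1-ol F1. TEMPO/PhI(OAc)2 in aqueous MeCN would give (3E,5Z)-4,6-dimethyl-18-phenyloctadeca-3,5-dienoic acid F2. Photooxygenation as in step 7 would give racemic 2-[(3S,6S)-4,6-dimethyl-6-(12-phenyldodecyl)-3,6-dihydro-1,2-dioxin-3-yl]acetic acid F3. Separation on the same type of chiral phase with an acidic modifier would then return the route at 19. The carboxymethyl group withdraws electron density from C3=C4, the alkene most exposed to ene attack, and oxidation of (3E,5Z)-dienols to 3,5-dienoic acids is known chemistry. Steps 8 and 10 are no longer needed.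

Step 9. The enantiomers may not separate to baseline, or the throughput on the chiral phase may be too low. The fallback is a lipase-catalysed kinetic resolution and sets out from 17. Burkholderia cepacia lipase with vinyl acetate in MTBE at about 30 °C should acylate one enantiomer preferentially; alcohol and acetate are then separated on silica. If the (3R,6R)-alcohol reacts faster, it is removed as (3R,6R)-2-[4,6-dimethyl-6-(12-phenyldodecyl)-3,6-dihydro-1,2-dioxin-3-yl]ethyl acetate F4 and the unreacted alcohol is 18. If the sense is the opposite, (3S,6S)-2-[4,6-dimethyl-6-(12-phenyldodecyl)-3,6-dihydro-1,2-dioxin-3-yl]ethyl acetate F5 is isolated and de-acetylated with the same lipase in pH 7 phosphate buffer, without base, to return the route at 18. The enzyme and the sense of selectivity would have to be found by screening.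

Step 11. This is the one step in which the dioxine meets a base, an oxidant and iodide together, so fragmentation through the allylic C3–H or slow reduction of the O–O bond by iodide may compete with cyclisation. The fallback is a base-free selenolactonisation and sets out from 19. PhSeCl in CH2Cl2 at −78 °C should deliver the same 5-exo, tether-controlled closure to give 5-(phenylselanyl)plakortolide L F6, (3S,4R,5S,6S), with selenium on C5 trans to the C4–O bond. Bu3SnH/AIBN in toluene at 80–110 °C would then cleave the C–Se bond and return the route at 21.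

Further compounds
F1 | step 7 | (3E,5Z)-4,6-dimethyl-18-phenyloctadeca-3,5-dien-1-ol | OCC/C=C(C)/C=C(/C)CCCCCCCCCCCCc1ccccc1
F2 | step 7 | (3E,5Z)-4,6-dimethyl-18-phenyloctadeca-3,5-dienoic acid | OC(=O)C/C=C(C)/C=C(/C)CCCCCCCCCCCCc1ccccc1
F3 | step 7 | rac-2-[(3S,6S)-4,6-dimethyl-6-(12-phenyldodecyl)-3,6-dihydro-1,2-dioxin-3-yl]acetic acid (racemate, one enantiomer drawn) | C[C@]1(CCCCCCCCCCCCc2ccccc2)C=C(C)[C@H](CC(=O)O)OO1
F4 | step 9 | (3R,6R)-2-[4,6-dimethyl-6-(12-phenyldodecyl)-3,6-dihydro-1,2-dioxin-3-yl]ethyl acetate | C[C@@]1(CCCCCCCCCCCCc2ccccc2)C=C(C)[C@@H](CCOC(C)=O)OO1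
F5 | step 9 | (3S,6S)-2-[4,6-dimethyl-6-(12-phenyldodecyl)-3,6-dihydro-1,2-dioxin-3-yl]ethyl acetate | C[C@]1(CCCCCCCCCCCCc2ccccc2)C=C(C)[C@H](CCOC(C)=O)OO1
F6 | step 11 | 5-(phenylselanyl)plakortolide L, (3S,4R,5S,6S) | C[C@]1(CCCCCCCCCCCCc3ccccc3)[C@@H]([Se]c3ccccc3)[C@]2(C)OC(=O)C[C@@H]2OO1
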